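**Plan**
- Retrosynthesis: first the twelve O-benzyl bonds are cut (global hydrogenolysis), then the interflavan C4(upper)–C8(lower) bond, giving a C4-activated tetra-O-benzylcatechin and octa-O-benzyl-epigallocatechin gallate.
- In the lower unit the cuts are, in order: the C3–H/C4–H pair (hydrogenation), the C3=C4 bond of the pyran ring (ring-closing metathesis), the C3–O gallate bond (acid addition to an alkyne), the vinyl group (Wittig) and O1–C2 (propargylic etherification).
- Enabling feature: in the lower pyran ring C3 carries the acyloxy group and C4 is a benzylic CH2 on the phloroglucinol ring. The C3–C4 single bond is therefore the reduced form of an enol-ester double bond, and the array C4–C4a–C8a–O1–C2–C3 is that of a 2-vinylaryl 2-acyloxyallyl ether.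
- Forward: the A ring (phloroglucinaldehyde) and B ring are joined through O1–C2, the gallate is placed on C3 as an enol ester, the pyran ring is closed at C3=C4 and reduced, and the catechin unit is attached last. The helpers (two terminal CH2 groups, the C3=C4 unsaturation) leave as ethylene and by hydrogenation.
- Stereochemistry: lower C2 from a Cu/pybox-catalysed propargylic etherification; lower C3 from hydrogenation anti to the C2 aryl group (2,3-cis); upper C2 and C3 from (+)-catechin; upper C4 from attack trans to the 3-OH in the coupling.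

Key step: step 7

Assumption: the (R,R)-Ph-pybox/Cu catalyst is taken to give the (S)-ether 6; if the first experiment shows the opposite sense of induction, the (S,S)-ligand is used and nothing else changes.
Assumption: 2,4,6-trihydroxybenzaldehyde, 3,4,5-tris(benzyloxy)benzaldehyde, 3,4,5-tris(benzyloxy)benzoic acid and (+)-catechin are bought.

**Step 1**
Reactants: 1 2,4,6-trihydroxybenzaldehyde
Product: 2 2,4-bis(benzyloxy)-6-hydroxybenzaldehyde
Conditions: BnBr (2.05 equiv), K2CO3 (2.2 equiv), DMF, 0 °C to rt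
Reagents that add atoms: benzyl bromide, BrCc1ccccc1
Why: Williamson etherification in which the hydroxyl hydrogen-bonded to the formyl group is the least nucleophilic and should stay free when two equivalents of bromide are used.

**Step 2**
Reactants: 3 3,4,5-tris(benzyloxy)benzaldehyde
Product: 4 rac-1-[3,4,5-tris(benzyloxy)phenyl]prop-2-yn-1-ol
Conditions: ethynylmagnesium bromide (1.5 equiv), THF, 0 °C; aq. NH4Cl
Reagents that add atoms: ethynylmagnesium bromide, C#C[Mg]Br
Why: Grignard 1,2-addition to a non-enolisable aryl aldehyde should give the racemic propargylic alcohol, whose centre is fixed only in step 4.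

**Step 3**
Reactants: 4 rac-1-[3,4,5-tris(benzyloxy)phenyl]prop-2-yn-1-ol
Product: 5 rac-1-[3,4,5-tris(benzyloxy)phenyl]prop-2-yn-1-yl acetate
Conditions: Ac2O, pyridine, DMAP (cat.), CH2Cl2, 0 °C to rt
Reagents that add atoms: acetic anhydride, CC(=O)OC(C)=O
Why: DMAP-catalysed acylation turns the hydroxyl into the leaving group needed for copper-allenylidene formation.

**Step 4**
Reactants: 5 rac-1-[3,4,5-tris(benzyloxy)phenyl]prop-2-yn-1-yl acetate; 2 2,4-bis(benzyloxy)-6-hydroxybenzaldehyde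
Product: 6 (S)-2,4-bis(benzyloxy)-6-({1-[3,4,5-tris(benzyloxy)phenyl]prop-2-yn-1-yl}oxy)benzaldehyde
Conditions: Cu(OTf)·½C6H6 (5 mol%), 2,6-bis[(4R)-4-phenyl-4,5-dihydrooxazol-2-yl]pyridine (10 mol%), iPr2NEt (1.2 equiv), THF, −20 to 0 °C
Reagents that add atoms: none
Why: Copper-catalysed enantioselective propargylic etherification, in which the phenoxide attacks the γ-carbon of a Cu-allenylidene inside the chiral pybox pocket, should convert both enantiomers of 5 into one ether and so set C2 by the ligand; the formyl group makes the phenol acidic and deactivates its ring towards C-alkylation.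

**Step 5**
Reactants: 6 (S)-2,4-bis(benzyloxy)-6-({1-[3,4,5-tris(benzyloxy)phenyl]prop-2-yn-1-yl}oxy)benzaldehyde
Product: 7 (S)-1,5-bis(benzyloxy)-2-ethenyl-3-({1-[3,4,5-tris(benzyloxy)phenyl]prop-2-yn-1-yl}oxy)benzene
Conditions: Ph3PCH3Br (1.3 equiv), KOtBu (1.25 equiv), THF, 0 °C; then 6, −78 to 0 °C; chromatography on Et3N-deactivated silica
Reagents that add atoms: methyltriphenylphosphonium bromide, C[P+](c1ccccc1)(c1ccccc1)c1ccccc1.[Br-]
Why: Wittig methylenation of a non-enolisable aldehyde, with an ylide too weakly basic to remove the alkyne or the propargylic hydrogen, so C2 should keep its configuration.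

**Step 6**
Reactants: 7 (S)-1,5-bis(benzyloxy)-2-ethenyl-3-({1-[3,4,5-tris(benzyloxy)phenyl]prop-2-yn-1-yl}oxy)benzene; 8 3,4,5-tris(benzyloxy)benzoic acid
Product: 9 (R)-3-[3,5-bis(benzyloxy)-2-ethenylphenoxy]-3-[3,4,5-tris(benzyloxy)phenyl]prop-1-en-2-yl 3,4,5-tris(benzyloxy)benzoate
Conditions: [RuCl2(p-cymene)]2 (1 mol%), P(2-furyl)3 (2 mol%), Na2CO3 (2 mol%), toluene, 50 °C
Reagents that add atoms: none
Why: Ruthenium-catalysed Markovnikov addition of a carboxylic acid to a terminal alkyne (carboxylate attack on the internal carbon of the Ru-bound alkyne, then protodemetalation) should place the gallate on C3 as a 1,1-disubstituted enol ester without any enolate chemistry at C2.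

**Step 7**
Reactants: 9 (R)-3-[3,5-bis(benzyloxy)-2-ethenylphenoxy]-3-[3,4,5-tris(benzyloxy)phenyl]prop-1-en-2-yl 3,4,5-tris(benzyloxy)benzoate
Product: 10 (R)-5,7-bis(benzyloxy)-2-[3,4,5-tris(benzyloxy)phenyl]-2H-chromen-3-yl 3,4,5-tris(benzyloxy)benzoate
Conditions: Ru-NHC 2-isopropoxybenzylidene catalyst (Hoveyda–Grubbs II, 10 mol%), 1,4-benzoquinone (20 mol%), toluene (5 mM), 80 °C, argon sparge
Reagents that add atoms: none
Why: Proposed new method: ring-closing metathesis in which the 1,1-disubstituted partner is an enol ester (a 2-acyloxyallyl aryl ether); the catalyst should initiate at the terminal styrene CH=CH2 (C4), the resulting aryl-substituted Ru alkylidene should add [2+2] across the CH2=C(OCOAr) unit with Ru on the CH2 carbon, and cycloreversion of the ruthenacyclobutane forms C3=C4 and releases Ru=CH2, loss of ethylene making the closure irreversible. The closest known reaction types are the ring-closing metathesis of 2-vinylaryl allyl ethers to 2H-chromenes and that of silyl or alkyl enol ethers with a second alkene to cyclic enol derivatives. The one ring closed is the six-membered pyran ring of a 2H-chromene, closed by forming the endocyclic C3=C4 bond from two terminal CH2 groups. No stereocentre is formed: C2 (R) lies outside the reacting carbons and is kept under neutral, non-ionising conditions, and C3 is left sp2 on purpose so that step 8 sets it under control of C2. The step needs the productive orientation of the cycloaddition (Ru must not settle on the acyloxy-bearing carbon as a Fischer carbene) and no Ru–H migration of the new double bond towards C2; the first is secured by the 1,1-disubstitution of the enol ester and the six-membered tether, the second by the benzoquinone additive and the absence of any other alkene.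

**Step 8**
Reactants: 10 (R)-5,7-bis(benzyloxy)-2-[3,4,5-tris(benzyloxy)phenyl]-2H-chromen-3-yl 3,4,5-tris(benzyloxy)benzoate
Product: 11 (2R,3R)-5,7-bis(benzyloxy)-2-[3,4,5-tris(benzyloxy)phenyl]chroman-3-yl 3,4,5-tris(benzyloxy)benzoate (octa-O-benzyl-epigallocatechin gallate)
Conditions: [Rh(nbd)(dppb)]BF4 (5 mol%), H2 (30 bar), CH2Cl2, rt
Reagents that add atoms: none
Why: Homogeneous rhodium hydrogenation of an enol ester bound through its ester carbonyl should add H2 syn to the face opposite the pseudo-axial C2 aryl group (held axial by A(1,2) strain with the 3-acyloxy group), which places the new C3–H trans to the aryl group and gives the 2,3-cis (3R) gallate, while benzyl ethers are inert to this catalyst.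

**Step 9**
Reactants: 12 (+)-catechin
Product: 13 (2R,3S)-5,7-bis(benzyloxy)-2-[3,4-bis(benzyloxy)phenyl]chroman-3-ol
Conditions: BnBr (4.4 equiv), K2CO3 (4.5 equiv), DMF, 0 °C to rt
Reagents that add atoms: benzyl bromide, BrCc1ccccc1
Why: Williamson etherification with a weak base should alkylate the four phenols and leave the secondary alcohol free.

**Step 10**
Reactants: 13 (2R,3S)-5,7-bis(benzyloxy)-2-[3,4-bis(benzyloxy)phenyl]chroman-3-ol
Product: 14 (2R,3S,4S)-5,7-bis(benzyloxy)-2-[3,4-bis(benzyloxy)phenyl]-4-(2-ethoxyethoxy)chroman-3-ol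
Conditions: DDQ (2 equiv), 2-ethoxyethanol (5 equiv), CH2Cl2, rt
Reagents that add atoms: 2-ethoxyethanol, CCOCCO
Why: DDQ benzylic oxidation (hydride abstraction from C4 to a cation stabilised by the A ring) followed by capture by the alcohol anti to the C2 aryl group should give the C4 ether, whose configuration does not matter because C4 is ionised again in step 11.

**Step 11**
Reactants: 14 (2R,3S,4S)-5,7-bis(benzyloxy)-2-[3,4-bis(benzyloxy)phenyl]-4-(2-ethoxyethoxy)chroman-3-ol; 11 octa-O-benzyl-epigallocatechin gallate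
Product: 15 dodeca-O-benzyl catechin-(4α→8)-epigallocatechin 3-O-gallate
Conditions: 11 (2.5 equiv, excess recovered), TMSOTf (0.5 equiv), CH2Cl2, −78 °C; Et3N quench
Reagents that add atoms: none
Why: Lewis-acid-promoted SN1 Friedel–Crafts alkylation, in which the C4 cation of the catechin unit is attacked by C8 of 11 (the less shielded of the two activated A-ring positions) on the face trans to the 3-OH, should give the 3,4-trans (4S, 4α) linkage under kinetic control at low temperature.

**Step 12**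
Reactants: 15 dodeca-O-benzyl catechin-(4α→8)-epigallocatechin 3-O-gallate
Product: 16 catechin-(4α→8)-epigallocatechin 3-O-gallate (CNP0246304.1)
Conditions: H2 (1 atm), 20% Pd(OH)2/C, THF/MeOH/H2O, rt; filtration, lyophilisation
Reagents that add atoms: none
Why: Neutral hydrogenolysis should remove all twelve benzyl ethers while the gallate ester, the acid-labile interflavan bond and the cyclic O1–C2 ethers are left intact.

**Compound list**
1 | 2,4,6-trihydroxybenzaldehyde | O=Cc1c(O)cc(O)cc1O | starting material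
2 | 2,4-bis(benzyloxy)-6-hydroxybenzaldehyde | O=Cc1c(O)cc(OCc2ccccc2)cc1OCc1ccccc1 | intermediate
3 | 3,4,5-tris(benzyloxy)benzaldehyde | O=Cc1cc(OCc2ccccc2)c(OCc2ccccc2)c(OCc2ccccc2)c1 | starting material
4 | rac-1-[3,4,5-tris(benzyloxy)phenyl]prop-2-yn-1-ol | C#CC(O)c1cc(OCc2ccccc2)c(OCc2ccccc2)c(OCc2ccccc2)c1 | intermediate
5 | rac-1-[3,4,5-tris(benzyloxy)phenyl]prop-2-yn-1-yl acetate | C#CC(OC(C)=O)c1cc(OCc2ccccc2)c(OCc2ccccc2)c(OCc2ccccc2)c1 | intermediate
6 | (S)-2,4-bis(benzyloxy)-6-({1-[3,4,5-tris(benzyloxy)phenyl]prop-2-yn-1-yl}oxy)benzaldehyde | O=Cc1c(O[C@@H](C#C)c2cc(OCc3ccccc3)c(OCc3ccccc3)c(OCc3ccccc3)c2)cc(OCc2ccccc2)cc1OCc1ccccc1 | intermediate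
7 | (S)-1,5-bis(benzyloxy)-2-ethenyl-3-({1-[3,4,5-tris(benzyloxy)phenyl]prop-2-yn-1-yl}oxy)benzene | C=Cc1c(O[C@@H](C#C)c2cc(OCc3ccccc3)c(OCc3ccccc3)c(OCc3ccccc3)c2)cc(OCc2ccccc2)cc1OCc1ccccc1 | intermediate
8 | 3,4,5-tris(benzyloxy)benzoic acid | OC(=O)c1cc(OCc2ccccc2)c(OCc2ccccc2)c(OCc2ccccc2)c1 | starting material
9 | (R)-3-[3,5-bis(benzyloxy)-2-ethenylphenoxy]-3-[3,4,5-tris(benzyloxy)phenyl]prop-1-en-2-yl 3,4,5-tris(benzyloxy)benzoate | C=Cc1c(O[C@@H](C(=C)OC(=O)c2cc(OCc3ccccc3)c(OCc3ccccc3)c(OCc3ccccc3)c2)c2cc(OCc3ccccc3)c(OCc3ccccc3)c(OCc3ccccc3)c2)cc(OCc2ccccc2)cc1OCc1ccccc1 | intermediate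
10 | (R)-5,7-bis(benzyloxy)-2-[3,4,5-tris(benzyloxy)phenyl]-2H-chromen-3-yl 3,4,5-tris(benzyloxy)benzoate | O=C(OC1=Cc2c(OCc3ccccc3)cc(OCc3ccccc3)cc2O[C@@H]1c1cc(OCc2ccccc2)c(OCc2ccccc2)c(OCc2ccccc2)c1)c1cc(OCc2ccccc2)c(OCc2ccccc2)c(OCc2ccccc2)c1 | intermediate
11 | (2R,3R)-5,7-bis(benzyloxy)-2-[3,4,5-tris(benzyloxy)phenyl]chroman-3-yl 3,4,5-tris(benzyloxy)benzoate | O=C(O[C@@H]1Cc2c(OCc3ccccc3)cc(OCc3ccccc3)cc2O[C@@H]1c1cc(OCc2ccccc2)c(OCc2ccccc2)c(OCc2ccccc2)c1)c1cc(OCc2ccccc2)c(OCc2ccccc2)c(OCc2ccccc2)c1 | intermediate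
12 | (+)-catechin, (2R,3S) | O[C@H]1Cc2c(O)cc(O)cc2O[C@@H]1c1ccc(O)c(O)c1 | starting material
13 | (2R,3S)-5,7-bis(benzyloxy)-2-[3,4-bis(benzyloxy)phenyl]chroman-3-ol | O[C@H]1Cc2c(OCc3ccccc3)cc(OCc3ccccc3)cc2O[C@@H]1c1ccc(OCc2ccccc2)c(OCc2ccccc2)c1 | intermediate
14 | (2R,3S,4S)-5,7-bis(benzyloxy)-2-[3,4-bis(benzyloxy)phenyl]-4-(2-ethoxyethoxy)chroman-3-ol | CCOCCO[C@H]1c2c(OCc3ccccc3)cc(OCc3ccccc3)cc2O[C@H](c2ccc(OCc3ccccc3)c(OCc3ccccc3)c2)[C@H]1O | intermediate
15 | dodeca-O-benzyl catechin-(4α→8)-epigallocatechin 3-O-gallate | O=C(O[C@@H]1Cc2c(OCc3ccccc3)cc(OCc3ccccc3)c([C@@H]3c4c(OCc5ccccc5)cc(OCc5ccccc5)cc4O[C@H](c4ccc(OCc5ccccc5)c(OCc5ccccc5)c4)[C@H]3O)c2O[C@@H]1c1cc(OCc2ccccc2)c(OCc2ccccc2)c(OCc2ccccc2)c1)c1cc(OCc2ccccc2)c(OCc2ccccc2)c(OCc2ccccc2)c1 | intermediate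
16 | catechin-(4α→8)-epigallocatechin 3-O-gallate (CNP0246304.1) | O=C(O[C@@H]1Cc2c(O)cc(O)c([C@@H]3c4c(O)cc(O)cc4O[C@H](c4ccc(O)c(O)c4)[C@H]3O)c2O[C@@H]1c1cc(O)c(O)c(O)c1)c1cc(O)c(O)c(O)c1 | target

**Step count**
Total: 12 steps. Longest linear sequence: 9 steps (steps 2, 3, 4, 5, 6, 7, 8, 11, 12, from aldehyde 3).

**Steps most likely to fail**

Step 7 (Proposed new method). The catalyst may be lost by transfer of the carbene to the acyloxy-bearing carbon, may be held as a chelate by the ortho-alkoxy benzylidene, or a ruthenium hydride may shift the new double bond towards C2. The fallback uses known chemistry, sets out from 7 and comes back at 11; it also bypasses steps 6 and 8. Semi-hydrogenation of the alkyne over Lindlar catalyst with quinoline should give (S)-1,5-bis(benzyloxy)-2-ethenyl-3-({1-[3,4,5-tris(benzyloxy)phenyl]prop-2-en-1-yl}oxy)benzene F1. Ordinary ring-closing metathesis of this styrene/allyl ether pair should give (S)-5,7-bis(benzyloxy)-2-[3,4,5-tris(benzyloxy)phenyl]-2H-chromene F2. Hydroboration–oxidation (BH3·THF, then NaOH/H2O2) anti to the aryl group should give the 2,3-trans alcohol penta-O-benzyl-gallocatechin F3. Oxidation with Dess–Martin periodinane should give (R)-5,7-bis(benzyloxy)-2-[3,4,5-tris(benzyloxy)phenyl]chroman-3-one F4, and L-Selectride at −78 °C should give the 2,3-cis alcohol penta-O-benzyl-epigallocatechin F5. Esterification of F5 with acid 8 (EDC, DMAP, CH2Cl2) gives 11.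

Step 4. The electron-rich ring may be propargylated at carbon instead of oxygen, or the ortho-formyl phenol may be poorly discriminated by the catalyst, with loss of enantiopurity. The fallback sets out from 4 and comes back at 6. Lipase-catalysed acylation (lipase PS, vinyl acetate) should, by the empirical rule for secondary alcohols, acylate the (R)-enantiomer to (R)-1-[3,4,5-tris(benzyloxy)phenyl]prop-2-yn-1-yl acetate F6, which is separated from the unreacted (S)-alcohol. Methanolysis (K2CO3, MeOH, 0 °C) should give (R)-1-[3,4,5-tris(benzyloxy)phenyl]prop-2-yn-1-ol F7. Mitsunobu etherification of F7 with the acidic phenol 2 (PPh3, DIAD, toluene, 0 °C) should then give 6 with inversion.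

Step 11. The dimer formed may react on with further electrophile (oligomerisation) when the nucleophile 11 is not in large excess, and some attack at C6 may occur. The fallback sets out from 13 and comes back at 16; it caps C8 of the catechin unit with bromine so that near-equimolar amounts can be used. NBS in CH2Cl2 should give (2R,3S)-8-bromo-5,7-bis(benzyloxy)-2-[3,4-bis(benzyloxy)phenyl]chroman-3-ol F8. DDQ with 2-ethoxyethanol should give the 8-bromo-4-(2-ethoxyethoxy) derivative F9. Coupling of F9 with 11 (TMSOTf, −78 °C) should give the 8-bromo analogue of 15, F10. Hydrogenolysis (H2, Pd(OH)2/C, Et3N) removes the bromine together with the benzyl groups and gives 16.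

**Further compounds**
F1 | step 7 | (S)-1,5-bis(benzyloxy)-2-ethenyl-3-({1-[3,4,5-tris(benzyloxy)phenyl]prop-2-en-1-yl}oxy)benzene | C=Cc1c(O[C@@H](C=C)c2cc(OCc3ccccc3)c(OCc3ccccc3)c(OCc3ccccc3)c2)cc(OCc2ccccc2)cc1OCc1ccccc1
F2 | step 7 | (S)-5,7-bis(benzyloxy)-2-[3,4,5-tris(benzyloxy)phenyl]-2H-chromene | C1=Cc2c(OCc3ccccc3)cc(OCc3ccccc3)cc2O[C@@H]1c1cc(OCc2ccccc2)c(OCc2ccccc2)c(OCc2ccccc2)c1
F3 | step 7 | (2R,3S)-5,7-bis(benzyloxy)-2-[3,4,5-tris(benzyloxy)phenyl]chroman-3-ol | O[C@H]1Cc2c(OCc3ccccc3)cc(OCc3ccccc3)cc2O[C@@H]1c1cc(OCc2ccccc2)c(OCc2ccccc2)c(OCc2ccccc2)c1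
F4 | step 7 | (R)-5,7-bis(benzyloxy)-2-[3,4,5-tris(benzyloxy)phenyl]chroman-3-one | O=C1Cc2c(OCc3ccccc3)cc(OCc3ccccc3)cc2O[C@@H]1c1cc(OCc2ccccc2)c(OCc2ccccc2)c(OCc2ccccc2)c1
F5 | step 7 | (2R,3R)-5,7-bis(benzyloxy)-2-[3,4,5-tris(benzyloxy)phenyl]chroman-3-ol | O[C@@H]1Cc2c(OCc3ccccc3)cc(OCc3ccccc3)cc2O[C@@H]1c1cc(OCc2ccccc2)c(OCc2ccccc2)c(OCc2ccccc2)c1
F6 | step 4 | (R)-1-[3,4,5-tris(benzyloxy)phenyl]prop-2-yn-1-yl acetate | CC(=O)O[C@H](C#C)c1cc(OCc2ccccc2)c(OCc2ccccc2)c(OCc2ccccc2)c1
F7 | step 4 | (R)-1-[3,4,5-tris(benzyloxy)phenyl]prop-2-yn-1-ol | O[C@H](C#C)c1cc(OCc2ccccc2)c(OCc2ccccc2)c(OCc2ccccc2)c1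
F8 | step 11 | (2R,3S)-8-bromo-5,7-bis(benzyloxy)-2-[3,4-bis(benzyloxy)phenyl]chroman-3-ol | O[C@H]1Cc2c(OCc3ccccc3)cc(OCc3ccccc3)c(Br)c2O[C@@H]1c1ccc(OCc2ccccc2)c(OCc2ccccc2)c1
F9 | step 11 | (2R,3S,4S)-8-bromo-5,7-bis(benzyloxy)-2-[3,4-bis(benzyloxy)phenyl]-4-(2-ethoxyethoxy)chroman-3-ol | CCOCCO[C@H]1c2c(OCc3ccccc3)cc(OCc3ccccc3)c(Br)c2O[C@H](c2ccc(OCc3ccccc3)c(OCc3ccccc3)c2)[C@H]1O
F10 | step 11 | 8-bromo (upper unit) analogue of 15 | O=C(O[C@@H]1Cc2c(OCc3ccccc3)cc(OCc3ccccc3)c([C@@H]3c4c(OCc5ccccc5)cc(OCc5ccccc5)c(Br)c4O[C@H](c4ccc(OCc5ccccc5)c(OCc5ccccc5)c4)[C@H]3O)c2O[C@@H]1c1cc(OCc2ccccc2)c(OCc2ccccc2)c(OCc2ccccc2)c1)c1cc(OCc2ccccc2)c(OCc2ccccc2)c(OCc2ccccc2)c1
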